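(The earlier runs and the new flask were computed on assumed constants.)

In a one-step world each starting complex takes one incoming ligand and is finished, so the number to hold is the ligand charged per starting complex charged, 1.05 in zeta, the count that names the limiting reagent; gamma has 1.58.

| flask | starting complex | incoming ligand | capture agent | remark | time |
|---|---|---|---|---|---|
| north | 0.076 M (fed, over 20 h) | 0.11 M | 0.0228 M | run made earlier; the fed solution adds 0.50 times the starting volume |  |
| south | 0.076 M (fed, over 20 h) | 0.17 M | 0.0228 M | run made earlier; the fed solution adds 0.50 times the starting volume |  |
| zeta | 0.076 M (fed, over 20 h) | 0.0800 M | 0.0228 M | the fed solution adds 0.50 times the starting volume | 8.0 d |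
| gamma | 0.076 M (fed, over 20 h) | 0.120 M | 0.0228 M | the fed solution adds 0.50 times the starting volume | 8.0 d |

- north (time / d: starting complex / %, complex with three exchanged / %): 0.625: 7.2, 3.1; 1.25: 1.4, 8.1; 2.50: 0.8, 15.4; 4.00: 0.2, 17.2; 8.00: 0.2, 18.2
- south (time / d: starting complex / %, complex with three exchanged / %): 0.625: 3.2, 5.1; 2.08: 0.2, 17.9; 4.00: 0, 19.1; 6.00: 0, 17.4; 8.00: 0.2, 15.3

(standard deviation of a reading: 0.5 percentage points)

- every charge counts on the volume at the start, and the solution that is fed holds the whole dose
- what has gone from starting complex into another species counts as reacted, even if it can come back
- percentages count the whole charge, also what has not yet gone in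

* part of the starting complex that has reacted at the end, zeta
* part of the starting complex that has reacted at the end, gamma
* what raising the concentration of incoming ligand from its lowest to its highest value here does to the part of the starting complex that has reacted (changes below 5 percentage points count as none) (no change / it falls / it rises)

I keep that world for the first step. During the feed over 20 h, north held 7.2 % of starting complex at 0.625 d. Read as a steady level, this means a fed complex lasts that fraction of the dosing time, about 0.0600 d. That is far shorter than the 2.50 d after which north showed 15.4 % of complex with three exchanged. In that one-step view zeta's ligand still exceeds its complex, so I expect zeta and gamma both to end near north's last reading, 99.8 % reacted, with no trend.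

The forecast counts the later exchanges as claims on the same ligand: “Ligand runs out while some starting complex survives”. It gives zeta 91 % (range 82 % to 98 %), gamma 99.7 % (range 98.5 % to 100 %), and for the trend, it rises. We part on zeta and on the trend.

The simulation gives zeta 99.5 %, gamma 99.7 %, and for the trend no change, with a change of 0.25 percentage points.

    starting complex + incoming ligand → leaving ligand + complex with one exchanged (k = 0.00132 M⁻¹ s⁻¹)
    complex with one exchanged + incoming ligand → leaving ligand + complex with two exchanged (k = 9.18 × 10⁻⁵ M⁻¹ s⁻¹)
    complex with two exchanged + incoming ligand → leaving ligand + complex with three exchanged (k = 0.00143 M⁻¹ s⁻¹)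
    complex with three exchanged + incoming ligand → leaving ligand + complex with four exchanged (k = 7.54 × 10⁻⁵ M⁻¹ s⁻¹)
    leaving ligand + starting complex ⇌ idle adduct, settled at all times (K = 3080 M⁻¹)
    complex with two exchanged + capture agent → trapped intermediate (k = 2.00 × 10⁻⁴ M⁻¹ s⁻¹)
    incoming ligand → decomposition product (k = 1.35 × 10⁻⁸ s⁻¹)

Of zeta's 1.05 ligand per complex, 1.01 has gone by 8.00 d, yet the idle adduct, which takes no incoming ligand in these equations and counts as reacted, holds 45.7 % of the starting complex. The shortage the forecast argued for shows in zeta at about 0.533 ligand per complex, where the answer has moved by 5 points with the other charges held. A neighbour of gamma charged with 2.63 ligand per complex has lost 2.03 by the end; in that neighbour 99.8 % has reacted, and complex with four exchanged stands at 39.7 %.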